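Dusk, spring and midnight are neighbouring flasks that share every charge except the free catalyst, and I want to know how much target each holds when the time is up.

    second substrate + free catalyst ⇌ catalyst intermediate B (K1 = 1100 M⁻¹, k1 = 75000 M⁻¹ s⁻¹)
    reagent + catalyst intermediate A → free catalyst + target (k2 = 4.25 × 10⁵ M⁻¹ s⁻¹)
    starting material + free catalyst ⇌ catalyst intermediate A (K3 = 22000 M⁻¹, k3 = 34900 M⁻¹ s⁻¹)
    solid substrate ⇌ starting material, rate k4*(cs4 - [starting material]) while solid is left; crystals form when [starting material] > cs4 (cs4 = 0.52 mM, k4 = 0.0474 s⁻¹)
    reagent + catalyst intermediate B → free catalyst + second product (k5 = 11500 M⁻¹ s⁻¹)

| flask | solid substrate | second substrate | reagent | free catalyst | time |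
|---|---|---|---|---|---|
| dusk | 1.0 mM | 1.00 mM | 1.00 mM | 5.0 µM | 25 s |
| spring | 1.0 mM | 1.00 mM | 1.00 mM | 10 µM | 25 s |
| midnight | 1.0 mM | 1.00 mM | 1.00 mM | 20 µM | 25 s |

- amount of target at the end, in percent of the solid substrate charged for dusk, spring, midnight, in this order
- how that number moves from the first to the last of them (falls, then rises / falls all the way / rises all the way / hardly changes / rises, then falls)

I turn the question round. For the row to rise all the way, I expect reagent to have to last through the run in the flask with the most catalyst, so I ask how long it survives the side route through catalyst intermediate B.

Two things can be frozen while reagent stands near its charge. Reagent uses up each catalyst intermediate A at 425 s⁻¹, and each free catalyst takes up starting material at 18.1 s⁻¹ with starting material at its solubility, so with use far faster than making, I count catalyst intermediate A as a minor form. Second substrate binds with a half-life of 0.00924 s, shorter than the 0.060 s in which reagent clears catalyst intermediate B at dusk, so I take that binding as an equilibrium. Free catalyst and catalyst intermediate B are then the resting state, and at the charged second substrate the latter holds 52.4% of the catalyst.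

Reagent therefore falls by a pseudo-first-order law on the side route. I call the resulting half-life the reagent clock: the half-life of reagent on the side route alone, with second substrate frozen at its charge. It is 23.0 s at dusk, 11.5 s at spring and 5.75 s at midnight. I take the opposite outcome to ask for a midnight clock as long as the run, but it is a quarter of 25 s, so the run holds 4.35 clocks, against 1.09 at dusk. I commit to a fall at the catalyst-rich end; my reckoning gives no figure for target.

The forecast gives 33%, 45% and 40%, a row that rises, then falls, with the reagent at midnight going “before much starting material has dissolved”.

The flasks give 30.8%, 42.4% and 38.0%, a row that rises, then falls, turning at 12 µM. At midnight, both reagent steps ran while reagent lasted: at 12.5 s the flask held 0.583 mM of second product, where the clock gives 0.778 mM, and at 25.0 s reagent stood at 0% of its charge with target at 38.0%. At spring, the clock gives 0.529 mM of second product for 12.5 s, the flask held 0.419 mM, and 5.1% of the reagent remained at the end.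

The numbers of this flask come from no measurement; the run is a simulation.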